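The benzene ring carries the side chain at C1, OMe at C3 and OH at C5. This 5-alkylresorcinol pattern maps onto a linear 3,5,7-triketo ester, and the C2 oxygen can be added later, para to the C5 phenol. The ring is therefore cut at C1–C6. In one operation a dioxinone is cracked to an acylketene, benzyl alcohol captures it, and the chain folds by aldol condensation and dehydrates to the arene. The precursor is a 2,2-dimethyl-1,3-dioxin-4-one whose C6 bears a 2,4-dioxoheptadecyl chain with an (R)-silyloxy group. This carbinol carbon is C3 of (R)-3-hydroxytetradecanoic acid and is never touched.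

Key step: step 5

Remarks on the chemistry
- **Numbering:** the ring is C1 side chain, C2 OAc, C3 OMe, C4 H, C5 OH, C6 H. The open-chain ester is numbered from its ester carbonyl (C1) to the carbinol carbon (C9).
- **Configuration:** in the hydroxy acid, the dioxinone precursor, the resorcylate and the target, the carbinol carbon ranks O > CH2 bound to an sp2 carbon > undecyl > H. It is R throughout with the same spatial arrangement. Only O–H, O–Si and O–acyl bonds change at this centre.
- **Choice of ester:** benzyl alcohol is the ketene trap.
  - Dioxinone cracking needs about 110 °C. A refluxing low-boiling alcohol does not reach this, whereas toluene with benzyl alcohol does at ambient pressure.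
  - The di-ortho-substituted benzoate then leaves by neutral hydrogenolysis instead of hot hydroxide.
  - This matters because loss of the silyl group while the carboxyl carbon is still on the ring would end in the 3,4-dihydroisocoumarin lactone.
- **Assumption:** the hydroxy acid is bought as the single R enantiomer, and its optical purity fixes that of the target.

Step 1
Reactants: 1 (R)-3-hydroxytetradecanoic acid
Product: 2 (R)-3-hydroxy-N-methoxy-N-methyltetradecanamide
Conditions: MeNH(OMe)·HCl, N-(3-dimethylaminopropyl)-N'-ethylcarbodiimide hydrochloride (EDC·HCl), 1-hydroxybenzotriazole (cat.), N-methylmorpholine, CH2Cl2, 0 °C → rt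
Reagents that add atoms: N,O-dimethylhydroxylamine hydrochloride, CNOC.Cl
Why: Carbodiimide-mediated amide coupling (Weinreb amide formation) in which the amine outruns the secondary hydroxyl for the activated carboxyl, and the stereocentre, being β to the carbonyl, is not at risk.

Step 2
Reactants: 2 (R)-3-hydroxy-N-methoxy-N-methyltetradecanamide
Product: 3 (R)-3-(tert-butyldimethylsilyloxy)-N-methoxy-N-methyltetradecanamide
Conditions: TBSCl, imidazole, DMF, rt
Reagents that add atoms: tert-butyldimethylsilyl chloride, CC(C)(C)[Si](C)(C)Cl
Why: Imidazole-promoted O-silylation of a secondary alcohol, which changes only the O–H bond and so keeps the R configuration, gives an ether that tolerates amide bases, 110 °C, carbonate and hydrogenolysis.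

Step 3
Reactants: 4 2,2,6-trimethyl-4H-1,3-dioxin-4-one; 5 acetyl chloride
Product: 7 2,2-dimethyl-6-(2-oxopropyl)-4H-1,3-dioxin-4-one, via lithium dienolate 6 (not isolated)
Conditions: 4 (2 equiv), LiN(SiMe3)2 (2 equiv), THF, −78 °C; then 5 (1 equiv), −78 °C; AcOH quench
Reagents that add atoms: none
Why: γ-Selective C-acylation of a dioxinone dienolate, a crossed Claisen-type condensation, for which two equivalents of dienolate 6 per acyl chloride are used because product 7 is the stronger acid and consumes one of them.

Step 4
Reactants: 7 2,2-dimethyl-6-(2-oxopropyl)-4H-1,3-dioxin-4-one; 3 (R)-3-(tert-butyldimethylsilyloxy)-N-methoxy-N-methyltetradecanamide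
Product: 9 6-[(R)-6-(tert-butyldimethylsilyloxy)-2,4-dioxoheptadecyl]-2,2-dimethyl-4H-1,3-dioxin-4-one, via dilithium dianion 8 (not isolated)
Conditions: 7 (1.5 equiv), LiN(i-Pr)2 (3.0 equiv), THF, −78 °C; then 3 (1.0 equiv), −78 → −20 °C; AcOH quench at −78 °C; rapid chromatography
Reagents that add atoms: none
Why: Claisen-type acylation of a 1,3-dicarbonyl dianion at its terminal, more reactive carbanion combined with the Weinreb ketone synthesis: the amide releases the ketone only on the acidic quench, which prevents over-addition and proton shuffling, and the low temperature holds back E1cB loss of the β-silyloxy group.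

Step 5
Reactants: 9 6-[(R)-6-(tert-butyldimethylsilyloxy)-2,4-dioxoheptadecyl]-2,2-dimethyl-4H-1,3-dioxin-4-one
Product: 13 benzyl 2,4-dihydroxy-6-[(R)-2-(tert-butyldimethylsilyloxy)tridecyl]benzoate, via acylketene 10 (not isolated), via benzyl triketo ester 11 (not isolated), via aldol carbinol 12 (not isolated)
Conditions: BnOH (3 equiv), PhMe, 110 °C; cool to rt; Cs2CO3 (2 equiv), THF, rt; then AcOH
Reagents that add atoms: benzyl alcohol, OCc1ccccc1
Why: Heating expels acetone from the dioxinone by a retro-hetero-Diels–Alder reaction, and acylketene 10 is intercepted by the excess benzyl alcohol before its own enol oxygen can close a 4-hydroxy-2-pyrone, giving the largely enolized ester 11. The closest known reaction type is the thermolysis, alcohol capture and aldol aromatization of diketo-dioxinones to 6-alkyl-β-resorcylates, side chains with a protected β-hydroxyl included. Under Cs2CO3 the C4 and C6 methylenes are deprotonated first, being more acidic than C2, yet neither has a ketone within six-ring reach, so the product-forming event is addition of the less abundant C2 carbanion to the C7 ketone, a 6-(enolexo)-exo-trig closure (6-(enolendo)-exo-trig if counted through the C3 enolate, also allowed) that makes ring bond C1–C6 of the target and gives carbinol 12. E1cB loss of one water and tautomerization make the sequence irreversible and erase the two transient stereocentres of 12, so no new stereocentre needs control, and the existing R centre, β to the carbonyl, cannot epimerize. The selectivity needed is aldol folding over the C6-to-ester Claisen closure (acylphloroglucinol) and over pyrone formation; it rests on the ketone being a far better electrophile than the enolate-conjugated ester under a mild carbonate base at room temperature, and any ester exchange is degenerate because benzyl alcohol is the only alcohol present. The enolate charge on the C5–C7 diketone keeps C8 from being deprotonated, which suppresses both β-elimination of the silyloxy group and the alternative C8-to-C3 aldol.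

Step 6
Reactants: 13 benzyl 2,4-dihydroxy-6-[(R)-2-(tert-butyldimethylsilyloxy)tridecyl]benzoate
Product: 14 benzyl 2-hydroxy-4-methoxy-6-[(R)-2-(tert-butyldimethylsilyloxy)tridecyl]benzoate
Conditions: MeI (1.1 equiv), K2CO3 (1.1 equiv), acetone, rt
Reagents that add atoms: iodomethane, CI
Why: Williamson etherification in which the 2-OH is tied up in a hydrogen bond to the ester carbonyl and is the weaker acid, so one equivalent of MeI alkylates the 4-OH, and since either mono-ether would give the same phenol once CO2 is lost, only double methylation has to be avoided.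

Step 7
Reactants: 14 benzyl 2-hydroxy-4-methoxy-6-[(R)-2-(tert-butyldimethylsilyloxy)tridecyl]benzoate
Product: 16 3-methoxy-5-[(R)-2-(tert-butyldimethylsilyloxy)tridecyl]phenol, via benzoic acid 15 (not isolated)
Conditions: H2 (1 atm), Pd/C (10 wt %), EtOAc, rt; filter, concentrate; DMSO, 120 °C, N2
Reagents that add atoms: none
Why: Neutral hydrogenolysis of the benzyl ester followed by thermal protodecarboxylation, the classical behaviour of orsellinic-type acids in which the ortho hydroxyl relays a proton to the ipso carbon and the two ortho substituents add steric relief, while the silyl ether stays on so that acid 15 cannot lactonize.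

Step 8
Reactants: 16 3-methoxy-5-[(R)-2-(tert-butyldimethylsilyloxy)tridecyl]phenol
Product: 17 3-[(R)-2-hydroxytridecyl]-5-methoxyphenol
Conditions: HF·pyridine, THF, 0 °C → rt
Reagents that add atoms: none
Why: Fluoride-driven cleavage of the Si–O bond with retention at carbon, placed after loss of CO2 (no lactone partner left) and before the oxidation (a phenol is a sturdier substrate for deprotection than a methoxyquinone).

Step 9
Reactants: 17 3-[(R)-2-hydroxytridecyl]-5-methoxyphenol
Product: 18 2-[(R)-2-hydroxytridecyl]-6-methoxy-1,4-benzoquinone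
Conditions: (KSO3)2NO (Fremy's salt, 2.5 equiv), aq KH2PO4, acetone–H2O, rt
Reagents that add atoms: potassium nitrosodisulfonate (KSO3)2NO, [K+].[K+].[O]N(S(=O)(=O)[O-])S(=O)(=O)[O-]
Why: Teuber oxidation, in which one nitrosodisulfonate radical removes the phenolic hydrogen, a second one bonds through oxygen to the free para carbon C2 and loss of imidodisulfonate gives the 1,4-quinone, a conversion well known for 3-methoxy-5-alkylphenols that leaves aliphatic alcohols alone.

Step 10
Reactants: 18 2-[(R)-2-hydroxytridecyl]-6-methoxy-1,4-benzoquinone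
Product: 20 (R)-1-(2,5-diacetoxy-3-methoxyphenyl)tridecan-2-yl acetate, via hydroquinone 19 (not isolated)
Conditions: Zn dust, Ac2O, pyridine, 4-(dimethylamino)pyridine (cat.), CH2Cl2, 0 °C → rt
Reagents that add atoms: acetic anhydride, CC(=O)OC(C)=O
Why: Reductive acetylation of a quinone, in which Zn delivers two electrons to give hydroquinone 19, which is acetylated as it forms and so cannot re-oxidize, while 4-(dimethylamino)pyridine catalysis carries the hindered C2 phenol and the secondary alcohol to their acetates by O-acylation with retention.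

Step 11
Reactants: 20 (R)-1-(2,5-diacetoxy-3-methoxyphenyl)tridecan-2-yl acetate
Product: 21 (R)-1-(2-acetoxy-5-hydroxy-3-methoxyphenyl)tridecan-2-yl acetate
Conditions: pyrrolidine (1.1 equiv), CH2Cl2, 0 °C, monitored; dilute aqueous acid wash
Reagents that add atoms: none
Why: Site-selective aminolysis of an aryl ester: alkyl acetates are inert to a secondary amine at 0 °C, the C2 acetate is shielded by its two ortho substituents (C1 side chain, C3 OMe) whereas the C5 acetate has only hydrogens beside it, the amine is close to limiting, and the phenol set free at C5 makes the para C2 aryloxide a poorer leaving group, which slows a second cleavage further.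

Compound list
1 | (R)-3-hydroxytetradecanoic acid | CCCCCCCCCCC[C@H](CC(=O)O)O | starting material
2 | (R)-3-hydroxy-N-methoxy-N-methyltetradecanamide | CCCCCCCCCCC[C@H](CC(=O)N(C)OC)O | intermediate
3 | (R)-3-(tert-butyldimethylsilyloxy)-N-methoxy-N-methyltetradecanamide | CCCCCCCCCCC[C@H](CC(=O)N(C)OC)O[Si](C)(C)C(C)(C)C | intermediate
4 | 2,2,6-trimethyl-4H-1,3-dioxin-4-one | CC1=CC(=O)OC(C)(C)O1 | starting material
5 | acetyl chloride | CC(Cl)=O | starting material
6 | lithium 2,2-dimethyl-6-methylidene-6H-1,3-dioxin-4-olate (dienolate of 4, formed in the flask) | [Li+].C=C1C=C([O-])OC(C)(C)O1 | intermediate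
7 | 2,2-dimethyl-6-(2-oxopropyl)-4H-1,3-dioxin-4-one | CC(=O)CC1=CC(=O)OC(C)(C)O1 | intermediate
8 | dilithium dianion of 7 (terminal enolate plus dioxinone dienolate, formed in the flask) | [Li+].[Li+].C=C([O-])C=C1C=C([O-])OC(C)(C)O1 | intermediate
9 | 6-[(R)-6-(tert-butyldimethylsilyloxy)-2,4-dioxoheptadecyl]-2,2-dimethyl-4H-1,3-dioxin-4-one | CCCCCCCCCCC[C@H](CC(=O)CC(=O)CC1=CC(=O)OC(C)(C)O1)O[Si](C)(C)C(C)(C)C | intermediate
10 | (R)-9-(tert-butyldimethylsilyloxy)icos-1-ene-1,3,5,7-tetraone (acylketene, formed in the flask) | CCCCCCCCCCC[C@H](CC(=O)CC(=O)CC(=O)C=C=O)O[Si](C)(C)C(C)(C)C | intermediate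
11 | benzyl (R)-9-(tert-butyldimethylsilyloxy)-3,5,7-trioxoicosanoate (formed in the flask) | CCCCCCCCCCC[C@H](CC(=O)CC(=O)CC(=O)CC(=O)OCc1ccccc1)O[Si](C)(C)C(C)(C)C | intermediate
12 | benzyl 2-hydroxy-4,6-dioxo-2-[(R)-2-(tert-butyldimethylsilyloxy)tridecyl]cyclohexane-1-carboxylate (ring centres transient and undefined, formed in the flask) | CCCCCCCCCCC[C@H](CC1(O)CC(=O)CC(=O)C1C(=O)OCc2ccccc2)O[Si](C)(C)C(C)(C)C | intermediate
13 | benzyl 2,4-dihydroxy-6-[(R)-2-(tert-butyldimethylsilyloxy)tridecyl]benzoate | CCCCCCCCCCC[C@H](Cc1cc(O)cc(O)c1C(=O)OCc2ccccc2)O[Si](C)(C)C(C)(C)C | intermediate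
14 | benzyl 2-hydroxy-4-methoxy-6-[(R)-2-(tert-butyldimethylsilyloxy)tridecyl]benzoate | CCCCCCCCCCC[C@H](Cc1cc(OC)cc(O)c1C(=O)OCc2ccccc2)O[Si](C)(C)C(C)(C)C | intermediate
15 | 2-hydroxy-4-methoxy-6-[(R)-2-(tert-butyldimethylsilyloxy)tridecyl]benzoic acid (formed in the flask) | CCCCCCCCCCC[C@H](Cc1cc(OC)cc(O)c1C(=O)O)O[Si](C)(C)C(C)(C)C | intermediate
16 | 3-methoxy-5-[(R)-2-(tert-butyldimethylsilyloxy)tridecyl]phenol | CCCCCCCCCCC[C@H](Cc1cc(OC)cc(O)c1)O[Si](C)(C)C(C)(C)C | intermediate
17 | 3-[(R)-2-hydroxytridecyl]-5-methoxyphenol | CCCCCCCCCCC[C@H](Cc1cc(OC)cc(O)c1)O | intermediate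
18 | 2-[(R)-2-hydroxytridecyl]-6-methoxy-1,4-benzoquinone | CCCCCCCCCCC[C@H](CC1=CC(=O)C=C(OC)C1=O)O | intermediate
19 | 2-[(R)-2-hydroxytridecyl]-6-methoxybenzene-1,4-diol (formed in the flask) | CCCCCCCCCCC[C@H](Cc1cc(O)cc(OC)c1O)O | intermediate
20 | (R)-1-(2,5-diacetoxy-3-methoxyphenyl)tridecan-2-yl acetate | CCCCCCCCCCC[C@H](Cc1cc(OC(C)=O)cc(OC)c1OC(C)=O)OC(C)=O | intermediate
21 | (R)-1-(2-acetoxy-5-hydroxy-3-methoxyphenyl)tridecan-2-yl acetate | CCCCCCCCCCC[C@H](Cc1cc(O)cc(OC)c1OC(C)=O)OC(C)=O | target

Total step count: 11
Longest linear sequence: 10 steps (1 → 21 through steps 1, 2 and 4 to 11). Step 3 is a one-step side branch.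

Steps most likely to fail

**Step 5 (key step).**
- What may go wrong: internal O-acylation of the acylketene outpacing capture by the alcohol, Claisen-type instead of aldol folding, or β-elimination of the silyloxy group during the base phase.
- Fallback: set out from 9 and aromatize without ever generating the ketene. Et3N in CH2Cl2 at room temperature lets the dioxinone α-carbon, as its vinylogous enolate, add to the same chain-bearing ketone. After loss of water this should give 7-hydroxy-2,2-dimethyl-5-[(R)-2-(tert-butyldimethylsilyloxy)tridecyl]-4H-1,3-benzodioxin-4-one F1, in which the ortho phenol and the carboxyl are tied up together as the acetonide. The single free phenol is methylated (MeI, K2CO3, acetone) to 7-methoxy-2,2-dimethyl-5-[(R)-2-(tert-butyldimethylsilyloxy)tridecyl]-4H-1,3-benzodioxin-4-one F2. Aqueous KOH in THF at 50 °C followed by cold acidification opens the acetonide ester to acid 15, where the route is rejoined for the thermal loss of CO2.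

**Step 4.**
- What may go wrong: proton transfer from the α-methylene of the amide to the basic dianion, followed by expulsion of silanolate, together with sluggish acylation.
- Fallback: set out from 3 and replace acylation by addition and oxidation. i-Bu2AlH in THF at −78 °C reduces the amide to (R)-3-(tert-butyldimethylsilyloxy)tetradecanal F3. Dianion 8 adds to this far better electrophile at −78 °C to give 6-[(6R)-6-(tert-butyldimethylsilyloxy)-4-hydroxy-2-oxoheptadecyl]-2,2-dimethyl-4H-1,3-dioxin-4-one F4, as a mixture at the new carbinol carbon that is of no consequence. Dess–Martin periodinane in CH2Cl2 oxidizes this alcohol and returns to the route at 9.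

**Step 11.**
- What may go wrong: insufficient discrimination between the two aryl acetates, or intermolecular acetyl transfer between phenols.
- Fallback: set out from 18 and mark the unhindered phenol positively instead of unmasking it last. Na2S2O4 in EtOAc–H2O gives hydroquinone 19, now isolated under N2. TBSCl (1 equiv) and imidazole in CH2Cl2 at 0 °C silylate the open C5 phenol to 4-(tert-butyldimethylsilyloxy)-2-[(R)-2-hydroxytridecyl]-6-methoxyphenol F5. Ac2O, pyridine and catalytic 4-(dimethylamino)pyridine acetylate the C2 phenol and the secondary alcohol to (R)-1-[2-acetoxy-5-(tert-butyldimethylsilyloxy)-3-methoxyphenyl]tridecan-2-yl acetate F6. HF·pyridine in THF removes the aryl silyl ether without touching the acetates and arrives at 21.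

Further compounds
F1 | step 5 | 7-hydroxy-2,2-dimethyl-5-[(R)-2-(tert-butyldimethylsilyloxy)tridecyl]-4H-1,3-benzodioxin-4-one | CCCCCCCCCCC[C@H](Cc1cc(O)cc2OC(C)(C)OC(=O)c12)O[Si](C)(C)C(C)(C)C
F2 | step 5 | 7-methoxy-2,2-dimethyl-5-[(R)-2-(tert-butyldimethylsilyloxy)tridecyl]-4H-1,3-benzodioxin-4-one | CCCCCCCCCCC[C@H](Cc1cc(OC)cc2OC(C)(C)OC(=O)c12)O[Si](C)(C)C(C)(C)C
F3 | step 4 | (R)-3-(tert-butyldimethylsilyloxy)tetradecanal | CCCCCCCCCCC[C@H](CC=O)O[Si](C)(C)C(C)(C)C
F4 | step 4 | 6-[(6R)-6-(tert-butyldimethylsilyloxy)-4-hydroxy-2-oxoheptadecyl]-2,2-dimethyl-4H-1,3-dioxin-4-one | CCCCCCCCCCC[C@H](CC(O)CC(=O)CC1=CC(=O)OC(C)(C)O1)O[Si](C)(C)C(C)(C)C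
F5 | step 11 | 4-(tert-butyldimethylsilyloxy)-2-[(R)-2-hydroxytridecyl]-6-methoxyphenol | CCCCCCCCCCC[C@H](Cc1cc(O[Si](C)(C)C(C)(C)C)cc(OC)c1O)O
F6 | step 11 | (R)-1-[2-acetoxy-5-(tert-butyldimethylsilyloxy)-3-methoxyphenyl]tridecan-2-yl acetate | CCCCCCCCCCC[C@H](Cc1cc(O[Si](C)(C)C(C)(C)C)cc(OC)c1OC(C)=O)OC(C)=O
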